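**Retrosynthetic overview**
1. Target 7 ⇐ bis-silyl ether 6 by fluoride desilylation. No ring is formed at any point; the only ring, the benzene ring, is bought as 2,5-dibromohydroquinone.
2. The C1 ketone and the C7 tertiary alcohol ⇐ diene 4. Both missing oxygens are put in by one twofold radical (hydrogen-atom-transfer) Markovnikov hydration, followed by oxidation of the benzylic alcohol.
3. Aryl–C1 bond ⇐ Mizoroki–Heck mono-vinylation of symmetrical dibromide 2 with the vinyl group of (S)-linalool 3.
4. The C3 stereocentre and the whole C10 chain come unchanged from the chiral pool, so the usual aldol of an aryl methyl ketone onto a methyl ketone is avoided.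

Assumption: (S)-(+)-linalool (coriandrol) is bought in high enantiomeric purity; its stereocentre is never touched, so the ee of the target equals that of the linalool used.

**Step 1**
Reactants: 1 2,5-dibromohydroquinone (2,5-dibromobenzene-1,4-diol)
Product: 2 1,4-dibromo-2,5-bis(tert-butyldimethylsilyloxy)benzene
Conditions: TBSCl (2.4 equiv), imidazole (5 equiv), DMF, rt
Reagents that add atoms: tert-butyldimethylsilyl chloride (TBSCl), CC(C)(C)[Si](C)(C)Cl
Why: Standard imidazole-promoted O-silylation of both phenols; it masks the oxidation-prone hydroquinone with groups that survive palladium, radical and oxidation chemistry and come off without acid or base.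

**Step 2**
Reactants: 2 1,4-dibromo-2,5-bis(tert-butyldimethylsilyloxy)benzene (2.5 equiv, excess recovered); 3 (S)-(+)-linalool, (3S)-3,7-dimethylocta-1,6-dien-3-ol
Product: 4 (3S,1E)-1-[4-bromo-2,5-bis(tert-butyldimethylsilyloxy)phenyl]-3,7-dimethylocta-1,6-dien-3-ol
Conditions: Pd2(dba)3 (2.5 mol%), [HP(t-Bu)3]BF4 (10 mol%), Cy2NMe (1.5 equiv), 1,4-dioxane, 70 °C
Reagents that add atoms: none
Why: Mizoroki–Heck reaction: zerovalent palladium inserts into one C–Br bond, the aryl group adds to the terminal carbon of the monosubstituted alkene only, and β-hydride elimination can occur only away from the quaternary carbinol, giving the E-styrene. The excess of symmetrical dibromide enforces mono-coupling and keeps the second bromine; the stereocentre is a spectator.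

**Step 3**
Reactants: 4 (3S,1E)-1-[4-bromo-2,5-bis(tert-butyldimethylsilyloxy)phenyl]-3,7-dimethylocta-1,6-dien-3-ol
Product: 5 (3S)-1-[4-bromo-2,5-bis(tert-butyldimethylsilyloxy)phenyl]-3,7-dimethyloctane-1,3,7-triol, mixture of C1 epimers
Conditions: Co(acac)2 (20 mol%), PhSiH3 (6 equiv), O2 (1 atm), THF/i-PrOH 1:1, rt
Reagents that add atoms: dioxygen, O=O
Why: Twofold Mukaiyama hydration: hydrogen-atom transfer from the hydride made from Co(acac)2 and PhSiH3 puts H on C2 and C6, and the resulting benzylic (C1) and tertiary (C7) radicals are trapped by O2 and reduced to alcohols. C3 is untouched, the new C1 centre is erased in step 4, and any ketone already formed here is compound 6.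

**Step 4**
Reactants: 5 (3S)-1-[4-bromo-2,5-bis(tert-butyldimethylsilyloxy)phenyl]-3,7-dimethyloctane-1,3,7-triol
Product: 6 (3S)-1-[4-bromo-2,5-bis(tert-butyldimethylsilyloxy)phenyl]-3,7-dihydroxy-3,7-dimethyloctan-1-one
Conditions: Dess–Martin periodinane (1.5 equiv), pyridine (4 equiv), CH2Cl2, 0 °C to rt
Reagents that add atoms: none
Why: Dess–Martin oxidation: only the secondary benzylic alcohol can be oxidised, the two tertiary alcohols are inert, and the pyridine buffer prevents acid-promoted dehydration of the new β-hydroxy ketone.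

**Step 5**
Reactants: 6 (3S)-1-[4-bromo-2,5-bis(tert-butyldimethylsilyloxy)phenyl]-3,7-dihydroxy-3,7-dimethyloctan-1-one
Product: 7 (3S)-1-(4-bromo-2,5-dihydroxyphenyl)-3,7-dihydroxy-3,7-dimethyloctan-1-one
Conditions: KHF2 (4 equiv), degassed MeOH, argon, rt
Reagents that add atoms: none
Why: Fluoride-mediated desilylation of aryl silyl ethers: KHF2 in methanol cleaves phenolic Si–O bonds at room temperature under near-neutral conditions, so the tertiary β-hydroxy ketone neither undergoes retro-aldol cleavage (which would racemise C3) nor dehydrates; the aryl bromide is untouched.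

**Compound list**
1 | 2,5-dibromohydroquinone | Oc1cc(Br)c(O)cc1Br | starting material
2 | 1,4-dibromo-2,5-bis(tert-butyldimethylsilyloxy)benzene | CC(C)(C)[Si](C)(C)Oc1cc(Br)c(O[Si](C)(C)C(C)(C)C)cc1Br | intermediate
3 | (S)-(+)-linalool, (3S)-3,7-dimethylocta-1,6-dien-3-ol | CC(C)=CCC[C@](C)(O)C=C | starting material
4 | (3S,1E)-1-[4-bromo-2,5-bis(tert-butyldimethylsilyloxy)phenyl]-3,7-dimethylocta-1,6-dien-3-ol | CC(C)=CCC[C@](C)(O)/C=C/c1cc(O[Si](C)(C)C(C)(C)C)c(Br)cc1O[Si](C)(C)C(C)(C)C | intermediate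
5 | (3S)-1-[4-bromo-2,5-bis(tert-butyldimethylsilyloxy)phenyl]-3,7-dimethyloctane-1,3,7-triol (C1 epimers) | CC(C)(O)CCC[C@](C)(O)CC(O)c1cc(O[Si](C)(C)C(C)(C)C)c(Br)cc1O[Si](C)(C)C(C)(C)C | intermediate
6 | (3S)-1-[4-bromo-2,5-bis(tert-butyldimethylsilyloxy)phenyl]-3,7-dihydroxy-3,7-dimethyloctan-1-one | CC(C)(O)CCC[C@](C)(O)CC(=O)c1cc(O[Si](C)(C)C(C)(C)C)c(Br)cc1O[Si](C)(C)C(C)(C)C | intermediate
7 | (3S)-1-(4-bromo-2,5-dihydroxyphenyl)-3,7-dihydroxy-3,7-dimethyloctan-1-one | CC(C)(O)CCC[C@](C)(O)CC(=O)c1cc(O)c(Br)cc1O | target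

**Totals**
Total step count: 5. Longest linear sequence: 5 steps (1 → 2 → 4 → 5 → 6 → 7); linalool 3 enters at step 2.

**Steps most likely to fail, with fallbacks**

Step 2 (mono-Heck on a hindered, electron-rich dibromide; risk of low conversion or double coupling). The fallback sets out from 3 and 2 and comes back at 5, replacing the Heck reaction by addition of an aryl-magnesium to an aldehyde.
- Hydroboration of the vinyl group of 3 with 9-BBN (THF, 0 °C to rt; the trisubstituted alkene is left alone) gives B-[(3R)-3-hydroxy-3,7-dimethyloct-6-en-1-yl]-9-borabicyclo[3.3.1]nonane F1 (the CIP label changes, the spatial arrangement does not).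
- Oxidation in the same flask (NaOH, H2O2) gives (3S)-3,7-dimethyloct-6-ene-1,3-diol F2.
- TEMPO/PhI(OAc)2 oxidises only the primary alcohol, giving (3S)-3-hydroxy-3,7-dimethyloct-6-enal F3.
- Separately, a single Br/Mg exchange on 2 (i-PrMgCl·LiCl, THF, 0 °C) gives [4-bromo-2,5-bis(tert-butyldimethylsilyloxy)phenyl]magnesium chloride F4.
- Addition of 2.2 equiv of this reagent to the aldehyde gives (3S)-1-[4-bromo-2,5-bis(tert-butyldimethylsilyloxy)phenyl]-3,7-dimethyloct-6-ene-1,3-diol F5 as C1 epimers.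
- Hydration of its one remaining alkene under the step 3 conditions gives 5.

Step 3 (twofold radical hydration; risk of incomplete reaction at the hindered styrene, or cyclisation of the C7 radical onto the styrene). The fallback sets out from 4 and comes back at 6, treating the two alkenes separately and making the C1–O bond by oxypalladation instead of a radical.
- Tsuji–Wacker oxidation (PdCl2 10 mol%, CuCl, O2, DMF/H2O, 40 °C) should put oxygen on benzylic C1, because C2 is neopentylic and inductively deactivated by the allylic hydroxyl. This gives (3S)-1-[4-bromo-2,5-bis(tert-butyldimethylsilyloxy)phenyl]-3-hydroxy-3,7-dimethyloct-6-en-1-one F6.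
- The isolated trisubstituted alkene, inert to the Wacker conditions, is then hydrated alone (Co(acac)2, PhSiH3, O2) to give 6; step 4 is skipped.

Step 5 (the free hydroquinone is air-sensitive and the tertiary aldol can cleave if the medium turns basic). The fallback sets out from 1 and comes back at 7, changing the protecting-group strategy to acid-labile acetals so that no fluoride or base meets the aldol.
- MOMCl/i-Pr2NEt (CH2Cl2, 0 °C) gives 1,4-dibromo-2,5-bis(methoxymethoxy)benzene F7.
- The step 2 Heck reaction with 3 gives (3S,1E)-1-[4-bromo-2,5-bis(methoxymethoxy)phenyl]-3,7-dimethylocta-1,6-dien-3-ol F8.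
- The step 3 hydration gives (3S)-1-[4-bromo-2,5-bis(methoxymethoxy)phenyl]-3,7-dimethyloctane-1,3,7-triol F9.
- The step 4 oxidation gives (3S)-1-[4-bromo-2,5-bis(methoxymethoxy)phenyl]-3,7-dihydroxy-3,7-dimethyloctan-1-one F10.
- Acid-catalysed transacetalisation (cat. HCl, MeOH, rt) gives 7.

**Further compounds**
F1 | step 2 | B-[(3R)-3-hydroxy-3,7-dimethyloct-6-en-1-yl]-9-borabicyclo[3.3.1]nonane | CC(C)=CCC[C@](C)(O)CCB1C2CCCC1CCC2
F2 | step 2 | (3S)-3,7-dimethyloct-6-ene-1,3-diol | CC(C)=CCC[C@](C)(O)CCO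
F3 | step 2 | (3S)-3-hydroxy-3,7-dimethyloct-6-enal | CC(C)=CCC[C@](C)(O)CC=O
F4 | step 2 | [4-bromo-2,5-bis(tert-butyldimethylsilyloxy)phenyl]magnesium chloride | CC(C)(C)[Si](C)(C)Oc1cc([Mg]Cl)c(O[Si](C)(C)C(C)(C)C)cc1Br
F5 | step 2 | (3S)-1-[4-bromo-2,5-bis(tert-butyldimethylsilyloxy)phenyl]-3,7-dimethyloct-6-ene-1,3-diol (C1 epimers) | CC(C)=CCC[C@](C)(O)CC(O)c1cc(O[Si](C)(C)C(C)(C)C)c(Br)cc1O[Si](C)(C)C(C)(C)C
F6 | step 3 | (3S)-1-[4-bromo-2,5-bis(tert-butyldimethylsilyloxy)phenyl]-3-hydroxy-3,7-dimethyloct-6-en-1-one | CC(C)=CCC[C@](C)(O)CC(=O)c1cc(O[Si](C)(C)C(C)(C)C)c(Br)cc1O[Si](C)(C)C(C)(C)C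
F7 | step 5 | 1,4-dibromo-2,5-bis(methoxymethoxy)benzene | COCOc1cc(Br)c(OCOC)cc1Br
F8 | step 5 | (3S,1E)-1-[4-bromo-2,5-bis(methoxymethoxy)phenyl]-3,7-dimethylocta-1,6-dien-3-ol | CC(C)=CCC[C@](C)(O)/C=C/c1cc(OCOC)c(Br)cc1OCOC
F9 | step 5 | (3S)-1-[4-bromo-2,5-bis(methoxymethoxy)phenyl]-3,7-dimethyloctane-1,3,7-triol (C1 epimers) | CC(C)(O)CCC[C@](C)(O)CC(O)c1cc(OCOC)c(Br)cc1OCOC
F10 | step 5 | (3S)-1-[4-bromo-2,5-bis(methoxymethoxy)phenyl]-3,7-dihydroxy-3,7-dimethyloctan-1-one | CC(C)(O)CCC[C@](C)(O)CC(=O)c1cc(OCOC)c(Br)cc1OCOC
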